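**Assumption:** atoms are numbered C1–C15 along the chain (C1 = alkyne CH, C15 = ethyl CH3). The SMILES then reads 3Z, 5S, 6S, 7R, 9E (ring-cis; Cl outranks C11), 12S, 13R, with the C7 and C13 substituents cis across the ring oxygen.

## Retrosynthetic overview

1. Target ⇒ alkyne desilylation, Z-selective Peterson enyne olefination at C4, cleavage of a vinyl group and O-acetylation ⇒ a syn vinyl chlorohydrin on the finished bromo-chloro-oxocene.
2. Key disconnection C5–C6: oxocene-2-carbaldehyde + α-chloroallyl anion. Allyl chloride becomes a nucleophile at its own C–Cl carbon, as (Z)-γ-chloroallyl-B(Ipc)2. Two normally electrophilic carbons are joined, and C5, C6 and the C5–Cl bond are set in one step.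
3. Aldehyde ⇒ ozonolysis of an isobutenyl group. C12–Br ⇒ invertive bromination. The only ring, the eight-membered chloro-oxocene, ⇒ RCM of an allyl/2-chloroallyl diene, closed before the key step.
4. Diene ⇒ chelation-controlled 2-chloroallylation (C11–C12) of an α-alkoxy aldehyde. C13–O ether ⇒ SN2 of the C7 alkoxide on an (S)-2-triflyloxybutanoate.
5. C7 carbinol ⇒ asymmetric allylboration of prenal.

## Route

Step 1
Reactants: 1 3-methylbut-2-enal (prenal); 2 allylmagnesium bromide
Product: 4 (4R)-6-methylhepta-1,5-dien-4-ol, via B-allylbis(isopinocampheyl)borane 3 (not isolated)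
Conditions: (+)-Ipc2BOMe [from (−)-α-pinene], 2, Et2O, −78 °C → rt; 1, −78 °C; NaOH, H2O2
Reagents that add atoms: none
Why: Brown asymmetric allylboration through a closed chair transition state, in which the (−)-α-pinene-derived ligands direct the allyl group to the Re face of the enal and set C7 as R.

Step 2
Reactants: 5 methyl (2S)-2-hydroxybutanoate
Product: 6 methyl (2S)-2-(trifluoromethylsulfonyloxy)butanoate
Conditions: Tf2O, 2,6-lutidine, CH2Cl2, −78 → 0 °C
Reagents that add atoms: trifluoromethanesulfonic anhydride, O=S(=O)(OS(=O)(=O)C(F)(F)F)C(F)(F)F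
Why: O-triflation does not touch the stereocentre and gives an α-carbonyl leaving group that reacts by clean SN2.

Step 3
Reactants: 4 (4R)-6-methylhepta-1,5-dien-4-ol; 6 methyl (2S)-2-(trifluoromethylsulfonyloxy)butanoate
Product: 8 methyl (2R)-2-{[(4R)-6-methylhepta-1,5-dien-4-yl]oxy}butanoate, via sodium (4R)-6-methylhepta-1,5-dien-4-olate 7 (not isolated)
Conditions: NaH, THF, 0 °C; 6, −40 → 0 °C
Reagents that add atoms: none
Why: Williamson-type SN2 etherification on the α-triflyloxy ester goes with inversion (S → R, setting C13), leaves the C7–O bond untouched, and the cold sodium alkoxide is too slow for anionic oxy-Cope rearrangement.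

Step 4
Reactants: 8 methyl (2R)-2-{[(4R)-6-methylhepta-1,5-dien-4-yl]oxy}butanoate
Product: 9 (2R)-2-{[(4R)-6-methylhepta-1,5-dien-4-yl]oxy}butanal
Conditions: iBu2AlH (1.1 equiv), CH2Cl2, −78 °C; aq potassium sodium tartrate
Reagents that add atoms: none
Why: Partial ester reduction stops at the aldehyde because the α-alkoxy group stabilises the aluminium hemiacetal at −78 °C, and the crude aldehyde is used at once to avoid epimerisation at C13.

Step 5
Reactants: 10 2,3-dichloroprop-1-ene
Product: 12 tributyl(2-chloroprop-2-en-1-yl)stannane, via tributylstannyllithium 11 (not isolated)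
Conditions: Bu3SnH, LiN(iPr)2, THF, 0 °C; 10, −78 °C → rt
Reagents that add atoms: tributyltin hydride, CCCC[SnH](CCCC)CCCC
Why: SN2 stannylation takes place only at the allylic chloride, since the vinylic chloride is inert to the stannyl anion.

Step 6
Reactants: 9 (2R)-2-{[(4R)-6-methylhepta-1,5-dien-4-yl]oxy}butanal; 12 tributyl(2-chloroprop-2-en-1-yl)stannane
Product: 13 (4R,5R)-2-chloro-5-{[(4R)-6-methylhepta-1,5-dien-4-yl]oxy}hept-1-en-4-ol
Conditions: MgBr2·OEt2 (2.5 equiv), CH2Cl2, −78 °C; 12, −78 → −20 °C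
Reagents that add atoms: none
Why: Keck-type chelation-controlled allylstannane addition, in which the five-membered Mg chelate of the carbonyl and ether oxygens exposes the face next to H-13 and gives the 12,13-syn (12R) alcohol.

Step 7
Reactants: 13 (4R,5R)-2-chloro-5-{[(4R)-6-methylhepta-1,5-dien-4-yl]oxy}hept-1-en-4-ol
Product: 14 (2R,3R,8R)-5-chloro-2-ethyl-8-(2-methylprop-1-en-1-yl)-3,4,7,8-tetrahydro-2H-oxocin-3-ol
Conditions: second-generation Grubbs catalyst (10 mol %), 1,4-benzoquinone (20 mol %), benzene (2 mM), 70 °C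
Reagents that add atoms: none
Why: Proposed new method: ring-closing metathesis of 2-chloro-1-alkenes is established for five- to seven-membered rings and is extended here to an eight-membered ether; the ruthenium alkylidene forms at the allyl terminus, the chloroalkene acts only as acceptor so that Ru=CH2 and no chlorocarbene is released, the gauche O12/O13 conformer already holds C11 gauche to the ether oxygen, the trisubstituted isobutenyl group is inert, and the ring size enforces the ring-cis (formally E) C9=C10 geometry.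

Step 8
Reactants: 14 (2R,3R,8R)-5-chloro-2-ethyl-8-(2-methylprop-1-en-1-yl)-3,4,7,8-tetrahydro-2H-oxocin-3-ol
Product: 15 (2R,3S,8R)-3-bromo-5-chloro-2-ethyl-8-(2-methylprop-1-en-1-yl)-3,4,7,8-tetrahydro-2H-oxocine
Conditions: CBr4, P(n-C8H17)3, 2,6-di-tert-butylpyridine, toluene, 70 °C
Reagents that add atoms: carbon tetrabromide, BrC(Br)(Br)Br
Why: Appel-type bromination displaces the alkoxyphosphonium ion by SN2 with inversion (12R → 12S), the electron-poor chloroalkene gives no homoallylic participation, and the hindered base protects the allylic ether from HBr.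

Step 9
Reactants: 15 (2R,3S,8R)-3-bromo-5-chloro-2-ethyl-8-(2-methylprop-1-en-1-yl)-3,4,7,8-tetrahydro-2H-oxocine
Product: 16 (2R,7S,8R)-7-bromo-5-chloro-8-ethyl-3,6,7,8-tetrahydro-2H-oxocine-2-carbaldehyde
Conditions: O3, CH2Cl2, −78 °C (Sudan Red 7B end point); Me2S, −78 °C → rt
Reagents that add atoms: ozone, [O-][O+]=O
Why: Chemoselective ozonolysis, because electrophilic ozone takes the electron-rich trialkyl alkene much faster than the chlorine-deactivated ring alkene and so releases the C6 aldehyde in one step.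

Step 10 (key step)
Reactants: 16 (2R,7S,8R)-7-bromo-5-chloro-8-ethyl-3,6,7,8-tetrahydro-2H-oxocine-2-carbaldehyde; 17 allyl chloride
Product: 19 (1S,2S)-1-[(2R,7S,8R)-7-bromo-5-chloro-8-ethyl-3,6,7,8-tetrahydro-2H-oxocin-2-yl]-2-chlorobut-3-en-1-ol, via [(Z)-3-chloroallyl]bis(isopinocampheyl)borane 18 (not isolated)
Conditions: 17, (+)-Ipc2BOMe, LiN(c-C6H11)2 [HN(c-C6H11)2, n-BuLi], Et2O–THF, −95 °C; BF3·OEt2; 16, −95 °C; H2O2, aq NaOAc, 0 °C
Reagents that add atoms: none
Why: Asymmetric γ-chloroallylboration, in which allyl chloride (normally an electrophile at C–Cl) is deprotonated and borylated in situ to 18, an α-chloroallyl-anion equivalent of reversed polarity whose chlorine-bearing carbon attacks the aldehyde carbon through a Zimmerman–Traxler chair; the Z geometry gives the 5,6-syn chlorohydrin and the (−)-α-pinene-derived ligands force Re-face attack (6S, hence 5S) against the Cornforth bias of the α-alkoxy aldehyde.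

Step 11
Reactants: 19 (1S,2S)-1-[(2R,7S,8R)-7-bromo-5-chloro-8-ethyl-3,6,7,8-tetrahydro-2H-oxocin-2-yl]-2-chlorobut-3-en-1-ol
Product: 20 (1S,2S)-1-[(2R,7S,8R)-7-bromo-5-chloro-8-ethyl-3,6,7,8-tetrahydro-2H-oxocin-2-yl]-2-chlorobut-3-en-1-yl acetate
Conditions: Ac2O, pyridine, DMAP (cat.), CH2Cl2, 0 °C
Reagents that add atoms: acetic anhydride, CC(=O)OC(C)=O
Why: Nucleophile-catalysed acetylation installs the natural ester under conditions too weakly basic to close the chlorohydrin to an epoxide.

Step 12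
Reactants: 20 (1S,2S)-1-[(2R,7S,8R)-7-bromo-5-chloro-8-ethyl-3,6,7,8-tetrahydro-2H-oxocin-2-yl]-2-chlorobut-3-en-1-yl acetate
Product: 21 (1S,2R)-1-[(2R,7S,8R)-7-bromo-5-chloro-8-ethyl-3,6,7,8-tetrahydro-2H-oxocin-2-yl]-2-chloro-3-oxopropyl acetate
Conditions: OsO4 (4 mol %), NaIO4, 2,6-lutidine, dioxane–H2O 3:1, rt
Reagents that add atoms: sodium periodate, [Na+].[O-]I(=O)(=O)=O (net oxygen source, relayed by catalytic OsO4, O=[Os](=O)(=O)=O)
Why: Lemieux–Johnson cleavage selects the accessible monosubstituted vinyl group over the hindered, chlorine-deactivated ring alkene, and the C5 descriptor changes to R only because CHO outranks C6 (no bond at C5 is touched).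

Step 13
Reactants: 22 trimethyl(prop-1-yn-1-yl)silane
Product: 24 tert-butyldimethyl[3-(trimethylsilyl)prop-2-yn-1-yl]silane, via 3-lithio-1-(trimethylsilyl)propyne 23 (not isolated)
Conditions: n-BuLi, THF, −20 °C; TBSCl, −78 °C → rt
Reagents that add atoms: tert-butyldimethylsilyl chloride, CC(C)(C)[Si](C)(C)Cl
Why: Propargylic lithiation followed by C-silylation at the less hindered propargylic terminus gives the Peterson reagent.

Step 14
Reactants: 21 (1S,2R)-1-[(2R,7S,8R)-7-bromo-5-chloro-8-ethyl-3,6,7,8-tetrahydro-2H-oxocin-2-yl]-2-chloro-3-oxopropyl acetate; 24 tert-butyldimethyl[3-(trimethylsilyl)prop-2-yn-1-yl]silane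
Product: 27 (1S,2S,3Z)-1-[(2R,7S,8R)-7-bromo-5-chloro-8-ethyl-3,6,7,8-tetrahydro-2H-oxocin-2-yl]-2-chloro-6-(trimethylsilyl)hex-3-en-5-yn-1-yl acetate, via lithiated bis-silylpropyne 25 (not isolated), via allenyltitanium triisopropoxide 26 (not isolated)
Conditions: 24, t-BuLi, THF, −78 °C; Ti(OiPr)4, −78 °C; 21, −78 °C → 0 °C; H2O
Reagents that add atoms: none
Why: Yamamoto–Peterson olefination, in which the weakly basic allenyltitanium adds through a cyclic transition state and the resulting β-silyl alkoxide undergoes syn elimination to give the Z enyne, without palladium (which would ionise the allylic chloride) and without enolising the α-chloro aldehyde.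

Step 15
Reactants: 27 (1S,2S,3Z)-1-[(2R,7S,8R)-7-bromo-5-chloro-8-ethyl-3,6,7,8-tetrahydro-2H-oxocin-2-yl]-2-chloro-6-(trimethylsilyl)hex-3-en-5-yn-1-yl acetate
Product: 28 (1S,2S,3Z)-1-[(2R,7S,8R)-7-bromo-5-chloro-8-ethyl-3,6,7,8-tetrahydro-2H-oxocin-2-yl]-2-chlorohex-3-en-5-yn-1-yl acetate (target)
Conditions: Bu4NF, AcOH (1:1), THF, −20 → 0 °C
Reagents that add atoms: none
Why: Buffered fluoride protodesilylation removes the alkynyl SiMe3 group within minutes, and the acetic acid keeps the medium non-basic so that the acetate, the allylic chloride and the secondary bromide survive.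

## Compound list

1 | 3-methylbut-2-enal | CC(C)=CC=O | starting material
2 | allylmagnesium bromide | C=CC[Mg]Br | starting material
3 | B-allylbis(isopinocampheyl)borane, ligands from (−)-α-pinene | C=CCB([C@H]1C[C@H]2C[C@H](C2(C)C)[C@@H]1C)[C@H]1C[C@H]2C[C@H](C2(C)C)[C@@H]1C | intermediate
4 | (4R)-6-methylhepta-1,5-dien-4-ol | C=CC[C@@H](O)C=C(C)C | intermediate
5 | methyl (2S)-2-hydroxybutanoate | CC[C@H](O)C(=O)OC | starting material
6 | methyl (2S)-2-(trifluoromethylsulfonyloxy)butanoate | CC[C@H](OS(=O)(=O)C(F)(F)F)C(=O)OC | intermediate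
7 | sodium (4R)-6-methylhepta-1,5-dien-4-olate | [Na+].[O-][C@H](CC=C)C=C(C)C | intermediate
8 | methyl (2R)-2-{[(4R)-6-methylhepta-1,5-dien-4-yl]oxy}butanoate | CC[C@@H](O[C@H](CC=C)C=C(C)C)C(=O)OC | intermediate
9 | (2R)-2-{[(4R)-6-methylhepta-1,5-dien-4-yl]oxy}butanal | CC[C@@H](O[C@H](CC=C)C=C(C)C)C=O | intermediate
10 | 2,3-dichloroprop-1-ene | C=C(Cl)CCl | starting material
11 | tributylstannyllithium | [Li][Sn](CCCC)(CCCC)CCCC | intermediate
12 | tributyl(2-chloroprop-2-en-1-yl)stannane | C=C(Cl)C[Sn](CCCC)(CCCC)CCCC | intermediate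
13 | (4R,5R)-2-chloro-5-{[(4R)-6-methylhepta-1,5-dien-4-yl]oxy}hept-1-en-4-ol | CC[C@@H](O[C@H](CC=C)C=C(C)C)[C@H](O)CC(Cl)=C | intermediate
14 | (2R,3R,8R)-5-chloro-2-ethyl-8-(2-methylprop-1-en-1-yl)-3,4,7,8-tetrahydro-2H-oxocin-3-ol (ring-cis C5=C6, 2,8-cis) | CC(C)=C[C@H]1C/C=C(/Cl)C[C@@H](O)[C@@H](CC)O1 | intermediate
15 | (2R,3S,8R)-3-bromo-5-chloro-2-ethyl-8-(2-methylprop-1-en-1-yl)-3,4,7,8-tetrahydro-2H-oxocine | CC(C)=C[C@H]1C/C=C(/Cl)C[C@H](Br)[C@@H](CC)O1 | intermediate
16 | (2R,7S,8R)-7-bromo-5-chloro-8-ethyl-3,6,7,8-tetrahydro-2H-oxocine-2-carbaldehyde | O=C[C@H]1C/C=C(/Cl)C[C@H](Br)[C@@H](CC)O1 | intermediate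
17 | allyl chloride (3-chloroprop-1-ene) | C=CCCl | starting material
18 | [(Z)-3-chloroallyl]bis(isopinocampheyl)borane, ligands from (−)-α-pinene | Cl/C=C\CB([C@H]1C[C@H]2C[C@H](C2(C)C)[C@@H]1C)[C@H]1C[C@H]2C[C@H](C2(C)C)[C@@H]1C | intermediate
19 | (1S,2S)-1-[(2R,7S,8R)-7-bromo-5-chloro-8-ethyl-3,6,7,8-tetrahydro-2H-oxocin-2-yl]-2-chlorobut-3-en-1-ol | C=C[C@H](Cl)[C@@H](O)[C@H]1C/C=C(/Cl)C[C@H](Br)[C@@H](CC)O1 | intermediate
20 | (1S,2S)-1-[(2R,7S,8R)-7-bromo-5-chloro-8-ethyl-3,6,7,8-tetrahydro-2H-oxocin-2-yl]-2-chlorobut-3-en-1-yl acetate | C=C[C@H](Cl)[C@@H](OC(C)=O)[C@H]1C/C=C(/Cl)C[C@H](Br)[C@@H](CC)O1 | intermediate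
21 | (1S,2R)-1-[(2R,7S,8R)-7-bromo-5-chloro-8-ethyl-3,6,7,8-tetrahydro-2H-oxocin-2-yl]-2-chloro-3-oxopropyl acetate | O=C[C@H](Cl)[C@@H](OC(C)=O)[C@H]1C/C=C(/Cl)C[C@H](Br)[C@@H](CC)O1 | intermediate
22 | trimethyl(prop-1-yn-1-yl)silane | CC#C[Si](C)(C)C | starting material
23 | 3-lithio-1-(trimethylsilyl)propyne | [Li]CC#C[Si](C)(C)C | intermediate
24 | tert-butyldimethyl[3-(trimethylsilyl)prop-2-yn-1-yl]silane | CC(C)(C)[Si](C)(C)CC#C[Si](C)(C)C | intermediate
25 | 1-(tert-butyldimethylsilyl)-1-lithio-3-(trimethylsilyl)prop-2-yne | [Li]C(C#C[Si](C)(C)C)[Si](C)(C)C(C)(C)C | intermediate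
26 | [3-(tert-butyldimethylsilyl)-1-(trimethylsilyl)propa-1,2-dien-1-yl]titanium triisopropoxide | CC(C)O[Ti](OC(C)C)(OC(C)C)C(=C=C[Si](C)(C)C(C)(C)C)[Si](C)(C)C | intermediate
27 | (1S,2S,3Z)-1-[(2R,7S,8R)-7-bromo-5-chloro-8-ethyl-3,6,7,8-tetrahydro-2H-oxocin-2-yl]-2-chloro-6-(trimethylsilyl)hex-3-en-5-yn-1-yl acetate | C[Si](C)(C)C#C/C=C\[C@H](Cl)[C@@H](OC(C)=O)[C@H]1C/C=C(/Cl)C[C@H](Br)[C@@H](CC)O1 | intermediate
28 | (1S,2S,3Z)-1-[(2R,7S,8R)-7-bromo-5-chloro-8-ethyl-3,6,7,8-tetrahydro-2H-oxocin-2-yl]-2-chlorohex-3-en-5-yn-1-yl acetate | C#C/C=C\[C@H](Cl)[C@@H](OC(C)=O)[C@H]1C/C=C(/Cl)C[C@H](Br)[C@@H](CC)O1 | target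

## Step count

Total step count: 15.

Longest linear sequence: 12 (steps 1, 3, 4, 6–12, 14, 15).

## Steps most likely to fail

**Step 7 (eight-membered RCM onto the 2-chloroalkene).** Metallacycle formation at the deactivated 1,1-disubstituted chloroalkene may lose to dimerisation or allyl isomerisation.
- The fallback sets out from 13 and comes back at 14. It takes the chlorine out of the metathesis event.
- Miyaura borylation of the alkenyl chloride (B2pin2, Pd2(dba)3, XPhos, KOAc, dioxane, 80 °C) gives the pinacol alkenylboronate diene F1.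
- Ring-closing metathesis of this 2-boryl-1-alkene with the second-generation Grubbs catalyst gives the cyclic alkenylboronate F2.
- Chlorodeboronation with CuCl2 in aqueous methanol replaces boron by chlorine with retention and delivers 14.

**Step 10 (key chloroallylboration).** The chiral borane must override the Cornforth preference of the α-alkoxy aldehyde, so the 6,7-selectivity may be low.
- The fallback sets out from 16 and comes back at 19. It replaces reagent control by substrate control, which here is matched to the target.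
- (E)-1,3-Dichloropropene and 11 give tributyl[(E)-3-chloroprop-2-en-1-yl]stannane F3, again a donor at a chlorine-bearing carbon.
- F3 is added to the MgBr2·OEt2 chelate of 16 in CH2Cl2. The Cram chelate fixes 6,7-syn (6S), and the open antiperiplanar transition state typical of γ-substituted allylstannanes fixes 5,6-syn.
- This step is an extrapolation from crotyl- and γ-alkoxyallylstannanes.

**Step 14 (Peterson olefination of 21).** The α-chloro-β-acetoxy aldehyde may epimerise at C5 or lose acetic acid before it is trapped.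
- The fallback sets out from 20 and comes back at 27, so the aldehyde 21 is never made.
- Vinyl bromide and trimethylsilylacetylene (PdCl2(PPh3)2, CuI, Et3N) give (but-3-en-1-yn-1-yl)trimethylsilane F4.
- Cross-metathesis of F4 with the vinyl group of 20 (second-generation Hoveyda–Grubbs catalyst, CH2Cl2, 40 °C) exploits the inherent Z preference of conjugated-enyne cross-metathesis. The ring chloroalkene stays inert.

## Further compounds

F1 | step 7 | (4R,5R)-5-{[(4R)-6-methylhepta-1,5-dien-4-yl]oxy}-2-(4,4,5,5-tetramethyl-1,3,2-dioxaborolan-2-yl)hept-1-en-4-ol | CC[C@@H](O[C@H](CC=C)C=C(C)C)[C@H](O)CC(=C)B1OC(C)(C)C(C)(C)O1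
F2 | step 7 | (2R,3R,8R)-2-ethyl-8-(2-methylprop-1-en-1-yl)-5-(4,4,5,5-tetramethyl-1,3,2-dioxaborolan-2-yl)-3,4,7,8-tetrahydro-2H-oxocin-3-ol | CC(C)=C[C@H]1C/C=C(/B2OC(C)(C)C(C)(C)O2)C[C@@H](O)[C@@H](CC)O1
F3 | step 10 | tributyl[(E)-3-chloroprop-2-en-1-yl]stannane | Cl/C=C/C[Sn](CCCC)(CCCC)CCCC
F4 | step 14 | (but-3-en-1-yn-1-yl)trimethylsilane | C=CC#C[Si](C)(C)C
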